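The route rests on cutting the bond between C1 of the central orsellinate ring (ring B, the carbon flanked by C2–OH and C6–CH3) and its ester carbonyl, whose oxygen is O-4 of the terminal ring C. That aryl–C(=O)–O–aryl unit is formally arene + CO + phenoxide, so a palladium-catalysed, CO-gas-free aryloxycarbonylation forms the C–C bond and completes the second depside link in one operation. The precursors are a preformed ring A–ring B depside carrying bromine at ring B C1, and the 4-O-formate of benzyl orsellinate, which supplies both the carbonyl carbon and the phenoxide. Benzyl groups are removed at the end by hydrogenolysis, which spares the acetate.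

Key step: step 12

Remark: the target has no stereocentre and no hindered axis (it is achiral), so no step has to set configuration. Ring A is the acetoxylated ring, ring B the central ring, ring C the ring with the free acid. Orsellinate numbering is used for ring positions (C1 bears the carboxyl carbon, C2 and C4 oxygen, C6 methyl).

**Ring A acid**

Step 1
Reactants: 1 2,4-dihydroxy-6-methylbenzaldehyde
Product: 2 2,4-bis(benzyloxy)-6-methylbenzaldehyde
Conditions: BnBr, K2CO3, DMF, 60 °C
Reagents that add atoms: benzyl bromide, BrCc1ccccc1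
Why: Williamson ether synthesis; warm DMF also alkylates the hydrogen-bonded 2-OH, so both phenols are masked as hydrogenolysable ethers.

Step 2
Reactants: 2 2,4-bis(benzyloxy)-6-methylbenzaldehyde
Product: 4 2,4-bis(benzyloxy)-6-methylphenol, via aryl formate 3 (not isolated)
Conditions: mCPBA, CH2Cl2, rt; then K2CO3 (cat.), MeOH, rt
Reagents that add atoms: mCPBA, O=C(OO)c1cccc(Cl)c1
Why: Baeyer–Villiger (Dakin-type) oxidation, in which the electron-rich aryl group migrates to give the aryl formate, which mild methanolysis cleaves to the phenol that becomes O-5 of ring A.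

Step 3
Reactants: 4 2,4-bis(benzyloxy)-6-methylphenol
Product: 5 2,4-bis(benzyloxy)-6-methylphenyl acetate
Conditions: Ac2O, pyridine, DMAP (cat.), CH2Cl2, rt
Reagents that add atoms: acetic anhydride, CC(=O)OC(C)=O
Why: DMAP-catalysed O-acetylation of the hindered phenol installs the acetate that the target keeps, at the only free hydroxyl present.

Step 4
Reactants: 5 2,4-bis(benzyloxy)-6-methylphenyl acetate
Product: 7 4,6-bis(benzyloxy)-3-formyl-2-methylphenyl acetate, via iminium salt 6 (not isolated)
Conditions: POCl3, DMF, 0 to 70 °C; then aq. NaOAc, rt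
Reagents that add atoms: N,N-dimethylformamide, CN(C)C=O; water, O
Why: Vilsmeier–Haack formylation; the chloroiminium ion should attack the ring carbon flanked by OBn and CH3 and para to the other OBn (the site preference of 3,5-dialkoxytoluenes) rather than the carbon between the two benzyloxy groups, and buffered hydrolysis should free the aldehyde without loss of the acetate.

Step 5
Reactants: 7 4,6-bis(benzyloxy)-3-formyl-2-methylphenyl acetate
Product: 8 3-acetoxy-4,6-bis(benzyloxy)-2-methylbenzoic acid
Conditions: NaClO2, NaH2PO4, 2-methyl-2-butene, t-BuOH/THF/H2O, 0 °C to rt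
Reagents that add atoms: sodium chlorite, [Na+].[O-]Cl=O
Why: Pinnick oxidation converts the hindered aldehyde into the acid in a weakly acidic buffer that leaves the aryl acetate and benzyl ethers intact, with the alkene scavenging HOCl.

**Ring B phenol**

Step 6
Reactants: 9 2-bromo-3-methylphenol
Product: 12 2-bromo-3-methyl-5-(4,4,5,5-tetramethyl-1,3,2-dioxaborolan-2-yl)phenol, via O-boryl ether 10 (not isolated), via bis-borylated arene 11 (not isolated)
Conditions: HBpin, THF, rt; then [Ir(OMe)(cod)]2 (cat.), dtbpy (cat.), B2pin2, 80 °C; then MeOH/H2O work-up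
Reagents that add atoms: bis(pinacolato)diboron, CC1(C)OB(OC1(C)C)B1OC(C)(C)C(C)(C)O1
Why: Iridium-catalysed C–H borylation after in situ O-borylation; steric control should send boron to the only C–H without an ortho neighbour (C5, para to Br), and the C–Br bond is tolerated.

Step 7
Reactants: 12 2-bromo-3-methyl-5-(4,4,5,5-tetramethyl-1,3,2-dioxaborolan-2-yl)phenol
Product: 13 2-[3-(benzyloxy)-4-bromo-5-methylphenyl]-4,4,5,5-tetramethyl-1,3,2-dioxaborolane
Conditions: BnBr, K2CO3, DMF, rt
Reagents that add atoms: benzyl bromide, BrCc1ccccc1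
Why: Williamson benzylation of the ortho-bromophenol under anhydrous carbonate conditions that a pinacol boronate tolerates.

Step 8
Reactants: 13 2-[3-(benzyloxy)-4-bromo-5-methylphenyl]-4,4,5,5-tetramethyl-1,3,2-dioxaborolane
Product: 14 3-(benzyloxy)-4-bromo-5-methylphenol
Conditions: 30% H2O2, aq. NaOH, THF, 0 °C to rt
Reagents that add atoms: hydrogen peroxide, OO
Why: Oxidation of the arylboronate (1,2-aryl shift from boron to oxygen) unveils the phenol para to bromine, so the two oxygens of ring B are differentiated without regiochemical ambiguity.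

**A–B depside**

Step 9
Reactants: 8 3-acetoxy-4,6-bis(benzyloxy)-2-methylbenzoic acid; 14 3-(benzyloxy)-4-bromo-5-methylphenol
Product: 15 3-(benzyloxy)-4-bromo-5-methylphenyl 3-acetoxy-4,6-bis(benzyloxy)-2-methylbenzoate
Conditions: EDC·HCl, DMAP, CH2Cl2, rt
Reagents that add atoms: none
Why: Steglich esterification via the acylpyridinium ion should couple the di-ortho-substituted acid with the unhindered phenol under conditions that do not disturb the aryl acetate.

**Ring C formate**

Step 10
Reactants: 16 2,4-dihydroxy-6-methylbenzoic acid (orsellinic acid)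
Product: 17 benzyl 2,4-dihydroxy-6-methylbenzoate (benzyl orsellinate)
Conditions: BnBr, KHCO3, DMF, rt
Reagents that add atoms: benzyl bromide, BrCc1ccccc1
Why: SN2 alkylation of the carboxylate; bicarbonate is too weak a base to bring the phenols into play, and room temperature avoids decarboxylation.

Step 11
Reactants: 17 benzyl 2,4-dihydroxy-6-methylbenzoate
Product: 18 benzyl 4-(formyloxy)-2-hydroxy-6-methylbenzoate
Conditions: HCO2H, Ac2O, 60 °C; then 17, NaOAc, toluene, 0 °C to rt
Reagents that add atoms: formic acid, O=CO (delivered as acetic formic anhydride, CC(=O)OC=O, formed in the flask with acetic anhydride)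
Why: O-formylation with the mixed anhydride should occur at the free 4-OH, because the 2-OH is tied up in a hydrogen bond to the ester carbonyl.

**Union and deprotection**

Step 12
Reactants: 15 3-(benzyloxy)-4-bromo-5-methylphenyl 3-acetoxy-4,6-bis(benzyloxy)-2-methylbenzoate; 18 benzyl 4-(formyloxy)-2-hydroxy-6-methylbenzoate
Product: 20 benzyl 4-{[4-{[3-acetoxy-4,6-bis(benzyloxy)-2-methylbenzoyl]oxy}-2-(benzyloxy)-6-methylbenzoyl]oxy}-2-hydroxy-6-methylbenzoate, via benzyl orsellinate 17 (not isolated), via carbon monoxide 19 (not isolated)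
Conditions: Pd(OAc)2 (5 mol %), P(t-Bu)3·HBF4 (20 mol %), NEt3, 18 (2 equiv), MeCN/toluene, 80 °C, sealed tube
Reagents that add atoms: none
Why: Triethylamine triggers decarbonylation of formate 18 to the 4-phenoxide of 17 and CO 19 inside the sealed vessel; Pd(0)/P(t-Bu)3 inserts into the C–Br bond of 15, migratory insertion of CO gives the aroyl–palladium species, and phenoxide attack with reductive elimination forms the ester, so the ring B C1–carbonyl bond and the B–C depside link arise together. The closest known reaction type is the palladium-catalysed aryloxycarbonylation of aryl bromides with aryl formates as CO surrogates. No ring is closed and no stereocentre is formed. The site of C–C bond formation is fixed by the bromine placed in steps 6 to 8; the chemoselectivity needed is O-4 over O-2 of 17, secured by the higher acidity of the 4-OH and by the hydrogen bond that ties the 2-OH to the benzyl ester carbonyl. The A–B ester is shielded by its two ortho substituents and the acetate sits on the more basic phenoxide, so the amine/phenoxide medium should not scramble acyl groups, and CO insertion is expected to outrun C–H arylation of the neighbouring benzyl ether.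

Step 13
Reactants: 20 benzyl 4-{[4-{[3-acetoxy-4,6-bis(benzyloxy)-2-methylbenzoyl]oxy}-2-(benzyloxy)-6-methylbenzoyl]oxy}-2-hydroxy-6-methylbenzoate
Product: 21 4-{[4-{[3-acetoxy-4,6-dihydroxy-2-methylbenzoyl]oxy}-2-hydroxy-6-methylbenzoyl]oxy}-2-hydroxy-6-methylbenzoic acid
Conditions: H2 (1 atm), 10% Pd/C, EtOAc, rt
Reagents that add atoms: none
Why: Catalytic hydrogenolysis should cleave the three benzyl ethers and the benzyl ester in one operation while the aryl esters and the phenolic acetate are inert, and the neutral aprotic medium should suppress acetyl migration to the neighbouring 4-OH.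

**Compound list**

1 | 2,4-dihydroxy-6-methylbenzaldehyde | Cc1cc(O)cc(O)c1C=O | starting material
2 | 2,4-bis(benzyloxy)-6-methylbenzaldehyde | Cc1cc(OCc2ccccc2)cc(OCc2ccccc2)c1C=O | intermediate
3 | 2,4-bis(benzyloxy)-6-methylphenyl formate (not isolated) | Cc1cc(OCc2ccccc2)cc(OCc2ccccc2)c1OC=O | intermediate
4 | 2,4-bis(benzyloxy)-6-methylphenol | Cc1cc(OCc2ccccc2)cc(OCc2ccccc2)c1O | intermediate
5 | 2,4-bis(benzyloxy)-6-methylphenyl acetate | CC(=O)Oc1c(C)cc(OCc2ccccc2)cc1OCc1ccccc1 | intermediate
6 | N-{[3-acetoxy-4,6-bis(benzyloxy)-2-methylphenyl]methylene}-N-methylmethanaminium chloride (not isolated) | CC(=O)Oc1c(C)c(C=[N+](C)C)c(OCc2ccccc2)cc1OCc1ccccc1.[Cl-] | intermediate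
7 | 4,6-bis(benzyloxy)-3-formyl-2-methylphenyl acetate | CC(=O)Oc1c(C)c(C=O)c(OCc2ccccc2)cc1OCc1ccccc1 | intermediate
8 | 3-acetoxy-4,6-bis(benzyloxy)-2-methylbenzoic acid | CC(=O)Oc1c(C)c(C(=O)O)c(OCc2ccccc2)cc1OCc1ccccc1 | intermediate
9 | 2-bromo-3-methylphenol | Cc1cccc(O)c1Br | starting material
10 | 2-(2-bromo-3-methylphenoxy)-4,4,5,5-tetramethyl-1,3,2-dioxaborolane (not isolated) | Cc1cccc(OB2OC(C)(C)C(C)(C)O2)c1Br | intermediate
11 | 2-[2-bromo-3-methyl-5-(4,4,5,5-tetramethyl-1,3,2-dioxaborolan-2-yl)phenoxy]-4,4,5,5-tetramethyl-1,3,2-dioxaborolane (not isolated) | Cc1cc(B2OC(C)(C)C(C)(C)O2)cc(OB2OC(C)(C)C(C)(C)O2)c1Br | intermediate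
12 | 2-bromo-3-methyl-5-(4,4,5,5-tetramethyl-1,3,2-dioxaborolan-2-yl)phenol | Cc1cc(B2OC(C)(C)C(C)(C)O2)cc(O)c1Br | intermediate
13 | 2-[3-(benzyloxy)-4-bromo-5-methylphenyl]-4,4,5,5-tetramethyl-1,3,2-dioxaborolane | Cc1cc(B2OC(C)(C)C(C)(C)O2)cc(OCc2ccccc2)c1Br | intermediate
14 | 3-(benzyloxy)-4-bromo-5-methylphenol | Cc1cc(O)cc(OCc2ccccc2)c1Br | intermediate
15 | 3-(benzyloxy)-4-bromo-5-methylphenyl 3-acetoxy-4,6-bis(benzyloxy)-2-methylbenzoate | CC(=O)Oc1c(C)c(C(=O)Oc2cc(C)c(Br)c(OCc3ccccc3)c2)c(OCc2ccccc2)cc1OCc1ccccc1 | intermediate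
16 | 2,4-dihydroxy-6-methylbenzoic acid (orsellinic acid) | Cc1cc(O)cc(O)c1C(=O)O | starting material
17 | benzyl 2,4-dihydroxy-6-methylbenzoate (benzyl orsellinate) | Cc1cc(O)cc(O)c1C(=O)OCc1ccccc1 | intermediate
18 | benzyl 4-(formyloxy)-2-hydroxy-6-methylbenzoate | Cc1cc(OC=O)cc(O)c1C(=O)OCc1ccccc1 | intermediate
19 | carbon monoxide (not isolated) | [C-]#[O+] | intermediate
20 | benzyl 4-{[4-{[3-acetoxy-4,6-bis(benzyloxy)-2-methylbenzoyl]oxy}-2-(benzyloxy)-6-methylbenzoyl]oxy}-2-hydroxy-6-methylbenzoate | CC(=O)Oc1c(C)c(C(=O)Oc2cc(C)c(C(=O)Oc3cc(C)c(C(=O)OCc4ccccc4)c(O)c3)c(OCc3ccccc3)c2)c(OCc2ccccc2)cc1OCc1ccccc1 | intermediate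
21 | 4-{[4-{[3-acetoxy-4,6-dihydroxy-2-methylbenzoyl]oxy}-2-hydroxy-6-methylbenzoyl]oxy}-2-hydroxy-6-methylbenzoic acid | CC(=O)Oc1c(O)cc(O)c(C(=O)Oc2cc(C)c(C(=O)Oc3cc(C)c(C(=O)O)c(O)c3)c(O)c2)c1C | target

**Step count**

Total steps: 13. Longest linear sequence: 8 steps (steps 1–5, 9, 12, 13).

**Steps most likely to fail**

Step 12. Oxidative addition and CO capture at the electron-rich, di-ortho-substituted C–Br bond may be slow, so that CO is lost, hydrodebromination or C–H arylation of the adjacent benzyl ether takes over, or the free phenoxide exchanges acyl groups. The fallback sets out from 15 and separates C–C bond formation from depside formation. Palladium-catalysed hydroxycarbonylation of 15 with acetic formic anhydride generated in situ (HCO2Li, Ac2O, LiCl, i-Pr2NEt, Pd/dppf, DMF, 80 °C) should give 4-{[3-acetoxy-4,6-bis(benzyloxy)-2-methylbenzoyl]oxy}-2-(benzyloxy)-6-methylbenzoic acid F1. This acid would then be esterified with the 4-OH of 17 by the trifluoroacetic anhydride method (TFAA, toluene, rt), which comes back to the route at 20.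

Step 4. Electrophilic attack on a ring that carries the acetoxy group may be sluggish, attack at the carbon between the two benzyloxy groups may compete, and the acetate may be lost during hydrolysis of the iminium salt. The fallback sets out from 5. Bromination with NBS in MeCN at 0 °C, which is reliably selective for the position next to the methyl group in 3,5-dialkoxytoluenes, should give 4,6-bis(benzyloxy)-3-bromo-2-methylphenyl acetate F2. Palladium-catalysed reductive carbonylation of F2 (CO/H2, Pd(OAc)2, di(1-adamantyl)-n-butylphosphine, TMEDA, toluene, 100 °C) comes back to the route at 7.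

Step 6. The O-boryl group formed in situ may steer part of the borylation to the C–H next to oxygen, and conversion of the ortho-bromophenol may stall. The fallback sets out from 9 and replaces the O-boryl mask by a bulky silyl ether. TBSCl/imidazole should give (2-bromo-3-methylphenoxy)(tert-butyl)dimethylsilane F3. Its iridium-catalysed borylation under pure steric control should give tert-butyl[2-bromo-3-methyl-5-(4,4,5,5-tetramethyl-1,3,2-dioxaborolan-2-yl)phenoxy]dimethylsilane F4. One-pot desilylation–benzylation of F4 (CsF, BnBr, DMF) comes back to the route at 13.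

Further compounds
F1 | step 12 | 4-{[3-acetoxy-4,6-bis(benzyloxy)-2-methylbenzoyl]oxy}-2-(benzyloxy)-6-methylbenzoic acid | CC(=O)Oc1c(C)c(C(=O)Oc2cc(C)c(C(=O)O)c(OCc3ccccc3)c2)c(OCc2ccccc2)cc1OCc1ccccc1
F2 | step 4 | 4,6-bis(benzyloxy)-3-bromo-2-methylphenyl acetate | CC(=O)Oc1c(C)c(Br)c(OCc2ccccc2)cc1OCc1ccccc1
F3 | step 6 | (2-bromo-3-methylphenoxy)(tert-butyl)dimethylsilane | Cc1cccc(O[Si](C)(C)C(C)(C)C)c1Br
F4 | step 6 | tert-butyl[2-bromo-3-methyl-5-(4,4,5,5-tetramethyl-1,3,2-dioxaborolan-2-yl)phenoxy]dimethylsilane | Cc1cc(B2OC(C)(C)C(C)(C)O2)cc(O[Si](C)(C)C(C)(C)C)c1Br
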